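**Plan**

- Retrosynthesis: (i) the 21 benzyl ethers and one aryl bromide go by hydrogenolysis. (ii) Ring C of the top unit is cut through O1–C2 and C3–C4 (retro-[4+2]) to an ortho-quinone methide on the top ring A and a (Z)-enol gallate of a styrene. (iii) The methide carbon is cut from the top ring A, giving an aldehyde at C6 of the middle unit plus 3,5-bis(benzyloxy)phenol, held together as a benzodioxaborin. (iv) The middle C4–bottom C8 bond is cut to two epicatechin gallate units.
- Enabling feature: in the top unit, O1 on C8a is ortho to C4a, whose benzylic carbon C4 carries a second electron-rich ring (C6 of the middle unit). O1–C8a–C4a–C4 is therefore a latent, strongly stabilised ortho-quinone methide, and C2–C3 (aryl on C2, acyloxy on C3, cis) is a latent Z-enol ester.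
- Forward: epicatechin → benzylated gallate → C4 ether, C8 bromide (temporary block), C6 iodide (handle) → 4β→8 dimer → C6 aldehyde → dioxaborin (temporary ring) → [4+2] that builds ring C of the top unit with its gallate → global hydrogenolysis.
- Stereochemistry: C2/C3 of the two lower units come from (−)-epicatechin. Middle C4 is set by anchimeric control of the 3-O-galloyl group. Top C2/C3 are cis from the Z-alkene, top C4 is trans from the cycloaddition transition state, and the absolute sense comes from a chiral phosphoric acid.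

Key step: step 11

Assumption: the (R)-enantiomer of the chiral phosphoric acid is taken as the one that directs the alkene to the required face of the quinone methide; if the sense of induction is the opposite, the (S)-enantiomer is used with no other change. The benzyl-protected gallic acid, phenol and aldehyde building blocks are taken as commercial.

**Route**

Step 1
Reactants: 1 (−)-epicatechin
Product: 2 5,7,3',4'-tetra-O-benzyl-(−)-epicatechin
Conditions: BnBr (4.4 equiv), K2CO3, DMF, 0 °C to rt, argon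
Reagents that add atoms: benzyl bromide, BrCc1ccccc1
Why: Williamson etherification of the four phenols with a carbonate base leaves the far less acidic secondary 3-OH free and, at low temperature, should not open ring C, so C2 and C3 stay 2R,3R.

Step 2
Reactants: 2 5,7,3',4'-tetra-O-benzyl-(−)-epicatechin; 3 3,4,5-tris(benzyloxy)benzoic acid
Product: 4 5,7,3',4'-tetra-O-benzyl-(−)-epicatechin 3-O-[3,4,5-tris(benzyloxy)benzoate] (heptabenzyl epicatechin gallate)
Conditions: DCC, DMAP (cat.), CH2Cl2, rt
Reagents that add atoms: none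
Why: Steglich esterification acylates the axial 3-OH with retention, since the C3–O bond is not touched.

Step 3
Reactants: 4 heptabenzyl epicatechin gallate
Product: 5 4β-(2-ethoxyethoxy) derivative of 4 (ether at C4 trans to the C3 ester)
Conditions: DDQ (2 equiv), 2-ethoxyethanol (5 equiv), CH2Cl2, rt
Reagents that add atoms: 2-ethoxyethanol, CCOCCO
Why: DDQ benzylic oxidation abstracts hydride from C4, the C–H activated by the three ring A oxygens, and the alcohol should capture the flavan-4-yl cation on the β face, anti to the 3-O-galloyl group that bridges the α face, which sets C4 trans to C3.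

Step 4
Reactants: 5 4β-(2-ethoxyethoxy) heptabenzyl epicatechin gallate
Product: 6 8-bromo derivative of 5
Conditions: NBS (1.05 equiv), CH2Cl2, −78 to 0 °C
Reagents that add atoms: N-bromosuccinimide, O=C1CCC(=O)N1Br
Why: electrophilic aromatic bromination goes to C8, the kinetically preferred position of a 5,7-di-O-benzyl ring A, and the bromine then blocks C8 until the last step.

Step 5
Reactants: 6 8-bromo-4β-(2-ethoxyethoxy) heptabenzyl epicatechin gallate
Product: 7 8-bromo-6-iodo derivative of 5
Conditions: NIS (1.2 equiv), DMF, rt, dark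
Reagents that add atoms: N-iodosuccinimide, O=C1CCC(=O)N1I
Why: electrophilic aromatic iodination can only go to C6, the last free position of the trioxygenated ring A, since ring B and the ester-deactivated gallate ring are much less reactive; the iodide is the handle for the later one-carbon homologation.

Step 6
Reactants: 7 8-bromo-6-iodo-4β-(2-ethoxyethoxy) heptabenzyl epicatechin gallate; 4 heptabenzyl epicatechin gallate (2 equiv)
Product: 8 dimer iodide, 8-bromo-6-iodo heptabenzyl epicatechin gallate-(4β→8)-heptabenzyl epicatechin gallate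
Conditions: TMSOTf (0.2 equiv), CH2Cl2, −78 to −40 °C, then Et3N
Reagents that add atoms: none
Why: Lewis acid ionisation of the C4 ether gives the flavan-4-yl cation, bridged on the α face by the 3-O-galloyl carbonyl, and Friedel–Crafts attack by C8 of 4 (its most nucleophilic ring A position) from the β face should set the middle C4 with the 3,4-trans (4β→8) configuration, while the halogens at C6 and C8 exclude self-condensation of the electrophile.

Step 7
Reactants: 8 dimer iodide
Product: 9 dimer aldehyde (CHO in place of I at C6 of the upper unit of 8)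
Conditions: Pd(PPh3)4 (5 mol %), CO (3 atm), Bu3SnH (1.2 equiv, slow addition), toluene, 50 °C
Reagents that add atoms: carbon monoxide, [C-]#[O+]
Why: palladium-catalysed reductive carbonylation, in which zerovalent palladium inserts into the C–I bond much faster than into the C–Br bond, CO insertion gives the acyl palladium and hydride transfer from the tin hydride releases the aldehyde; no stereocentre is involved.

Step 8
Reactants: 9 dimer aldehyde; 10 3,5-bis(benzyloxy)phenol (1.5 equiv)
Product: 11 benzodioxaborin, 5,7-bis(benzyloxy)-2-phenyl-4H-1,3,2-benzodioxaborin carrying at its C4 the C6 of the upper unit of the dimer (both epimers at the dioxaborin C4)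
Conditions: PhB(OH)2 (1.5 equiv), EtCO2H (0.3 equiv), 4 Å MS, toluene, 80 °C
Reagents that add atoms: phenylboronic acid, OB(O)c1ccccc1
Why: boronic acid-templated ortho-specific hydroxyalkylation of a phenol, in which the aryl boronate half ester of 10 binds the aldehyde and delivers it to the ortho carbon through a six-membered transition state and the product is locked as the cyclic boronate, which holds back ionisation and a second arylation; the new carbinol centre forms as a mixture that converges in step 11.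

Step 9
Reactants: 12 3,4-bis(benzyloxy)benzaldehyde
Product: 13 1,2-bis(benzyloxy)-4-ethynylbenzene
Conditions: dimethyl (1-diazo-2-oxopropyl)phosphonate (Ohira–Bestmann reagent), K2CO3, MeOH/THF, rt
Reagents that add atoms: dimethyl (1-diazo-2-oxopropyl)phosphonate, CC(=O)C(=[N+]=[N-])P(=O)(OC)OC
Why: Seyferth–Gilbert homologation in its Ohira–Bestmann form converts the non-enolisable aryl aldehyde into the terminal alkyne under mild base.

Step 10
Reactants: 13 1,2-bis(benzyloxy)-4-ethynylbenzene; 3 3,4,5-tris(benzyloxy)benzoic acid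
Product: 14 (Z)-2-[3,4-bis(benzyloxy)phenyl]ethenyl 3,4,5-tris(benzyloxy)benzoate
Conditions: Ru(η3-2-methylallyl)2(dppb) (2 mol %; dppb = Ph2P(CH2)4PPh2), toluene, 65 °C
Reagents that add atoms: none
Why: ruthenium-catalysed anti-Markovnikov addition of a carboxylic acid to a terminal alkyne runs through a ruthenium vinylidene whose α carbon takes the carboxylate, and protonolysis should give the Z-enol ester selectively.

Step 11
Reactants: 11 benzodioxaborin; 14 (Z)-enol gallate (5 equiv)
Product: 17 per-O-benzylated 8-bromo trimer (21 benzyl ethers; bromine at C8 of the middle unit), via free carbinol 15 (not isolated), via ortho-quinone methide 16 (not isolated)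
Conditions: pinacol (1.05 equiv, slow addition), (R)-TRIP [(R)-3,3'-bis(2,4,6-triisopropylphenyl)-1,1'-binaphthyl-2,2'-diyl hydrogen phosphate, 15 mol %], 5 Å MS, toluene, high dilution, −20 °C to rt
Reagents that add atoms: none
Why: Proposed new method: pinacol takes the boron off 11 to release carbinol 15, the chiral phosphoric acid dehydrates it to the hydrogen-bonded ortho-quinone methide 16 (O1=C8a–C4a=C4 of the future top unit), and this oxadiene adds the electron-rich Z-alkene 14 in an inverse-electron-demand hetero-Diels–Alder reaction, the closest known reaction type being the chiral Brønsted acid catalysed [4+2] of ortho-hydroxybenzhydrol-derived quinone methides with styrenes, which has not been shown for an enol ester of a styrene or on a flavan oligomer. Ring C of the top unit closes by a concerted but asynchronous intermolecular [4+2] cycloaddition in which the C3–C4 bond leads and the O1–C2 bond follows. The regiochemistry should follow from the para-benzyloxy group of ring B, which makes C2 the cation-stabilising terminus and the ester-bearing carbon the nucleophilic one, the acyloxy oxygen being too weak a donor to reverse this. C2 and C3 should come out cis (both R in the target) because the Z geometry of 14 is transferred suprafacially, and C4 should come out trans to the C3 ester (4β, S in the target) because the acyloxy group turns away from the twisted, doubly ortho-benzyloxylated middle-unit ring on the methide carbon across the forming C3–C4 bond. The attacked face, and with it the absolute configuration of all three centres, is set by the chiral phosphate bound to the quinone methide oxygen, because the six existing stereocentres are too remote to bias it. The step needs the alkene to outrun Friedel–Crafts capture of the quinone methide by C6 of the bottom unit or by the phenol ring of a second molecule of 15, which slow release of 15 at high dilution in the presence of a fivefold excess of 14 should secure.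

Step 12
Reactants: 17 per-O-benzylated 8-bromo trimer
Product: 18 epicatechin-3-O-gallate-(4β→6)-epicatechin-3-O-gallate-(4β→8)-epicatechin-3-O-gallate (target)
Conditions: H2 (1 atm), Pd(OH)2/C, Et3N (1.5 equiv), THF/MeOH/H2O, rt
Reagents that add atoms: none
Why: heterogeneous hydrogenolysis should cleave the 21 benzyl ethers and the aryl C–Br bond while the gallate esters, the cyclic benzylic ethers and the interflavan bonds survive, so no stereocentre is touched.

**Compound list**

1 | (−)-epicatechin, (2R,3R)-2-(3,4-dihydroxyphenyl)chromane-3,5,7-triol | O[C@@H]1Cc2c(O)cc(O)cc2O[C@@H]1c1ccc(O)c(O)c1 | starting material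

2 | 5,7,3',4'-tetra-O-benzyl-(−)-epicatechin (2R,3R, 3-OH free) | O[C@@H]1Cc2c(OCc5ccccc5)cc(OCc5ccccc5)cc2O[C@@H]1c1ccc(OCc5ccccc5)c(OCc5ccccc5)c1 | intermediate

3 | 3,4,5-tris(benzyloxy)benzoic acid | OC(=O)c1cc(OCc2ccccc2)c(OCc2ccccc2)c(OCc2ccccc2)c1 | starting material

4 | heptabenzyl epicatechin gallate, 5,7,3',4'-tetra-O-benzyl-(−)-epicatechin 3-O-[3,4,5-tris(benzyloxy)benzoate] (2R,3R) | O=C(O[C@@H]1Cc2c(OCc5ccccc5)cc(OCc5ccccc5)cc2O[C@@H]1c1ccc(OCc5ccccc5)c(OCc5ccccc5)c1)c1cc(OCc5ccccc5)c(OCc5ccccc5)c(OCc5ccccc5)c1 | intermediate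

5 | 4β-(2-ethoxyethoxy) derivative of 4 (2,3-cis, 3,4-trans) | CCOCCO[C@@H]1[C@@H](OC(=O)c2cc(OCc5ccccc5)c(OCc5ccccc5)c(OCc5ccccc5)c2)[C@@H](c2ccc(OCc5ccccc5)c(OCc5ccccc5)c2)Oc2cc(OCc5ccccc5)cc(OCc5ccccc5)c12 | intermediate

6 | 8-bromo-4β-(2-ethoxyethoxy) heptabenzyl epicatechin gallate | CCOCCO[C@@H]1[C@@H](OC(=O)c2cc(OCc5ccccc5)c(OCc5ccccc5)c(OCc5ccccc5)c2)[C@@H](c2ccc(OCc5ccccc5)c(OCc5ccccc5)c2)Oc2c(Br)c(OCc5ccccc5)cc(OCc5ccccc5)c12 | intermediate

7 | 8-bromo-6-iodo-4β-(2-ethoxyethoxy) heptabenzyl epicatechin gallate | CCOCCO[C@@H]1[C@@H](OC(=O)c2cc(OCc5ccccc5)c(OCc5ccccc5)c(OCc5ccccc5)c2)[C@@H](c2ccc(OCc5ccccc5)c(OCc5ccccc5)c2)Oc2c(Br)c(OCc5ccccc5)c(I)c(OCc5ccccc5)c12 | intermediate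

8 | dimer iodide, 8-bromo-6-iodo heptabenzyl epicatechin gallate-(4β→8)-heptabenzyl epicatechin gallate (interflavan bond trans to the upper 3-O-galloyl group) | Ic1c(OCc5ccccc5)c(Br)c3c(c1OCc5ccccc5)[C@H](c2c(OCc5ccccc5)cc(OCc5ccccc5)c4c2O[C@H](c2ccc(OCc5ccccc5)c(OCc5ccccc5)c2)[C@H](OC(=O)c2cc(OCc5ccccc5)c(OCc5ccccc5)c(OCc5ccccc5)c2)C4)[C@@H](OC(=O)c2cc(OCc5ccccc5)c(OCc5ccccc5)c(OCc5ccccc5)c2)[C@@H](c2ccc(OCc5ccccc5)c(OCc5ccccc5)c2)O3 | intermediate

9 | dimer aldehyde, as 8 with a formyl group at C6 of the upper unit | O=Cc1c(OCc5ccccc5)c(Br)c3c(c1OCc5ccccc5)[C@H](c2c(OCc5ccccc5)cc(OCc5ccccc5)c4c2O[C@H](c2ccc(OCc5ccccc5)c(OCc5ccccc5)c2)[C@H](OC(=O)c2cc(OCc5ccccc5)c(OCc5ccccc5)c(OCc5ccccc5)c2)C4)[C@@H](OC(=O)c2cc(OCc5ccccc5)c(OCc5ccccc5)c(OCc5ccccc5)c2)[C@@H](c2ccc(OCc5ccccc5)c(OCc5ccccc5)c2)O3 | intermediate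

10 | 3,5-bis(benzyloxy)phenol | Oc1cc(OCc2ccccc2)cc(OCc2ccccc2)c1 | starting material

11 | benzodioxaborin, 5,7-bis(benzyloxy)-2-phenyl-4H-1,3,2-benzodioxaborin-4-yl group at C6 of the upper unit of the dimer (dioxaborin C4 as both epimers) | C7(OB(c6ccccc6)Oc8cc(OCc5ccccc5)cc(OCc5ccccc5)c78)c1c(OCc5ccccc5)c(Br)c3c(c1OCc5ccccc5)[C@H](c2c(OCc5ccccc5)cc(OCc5ccccc5)c4c2O[C@H](c2ccc(OCc5ccccc5)c(OCc5ccccc5)c2)[C@H](OC(=O)c2cc(OCc5ccccc5)c(OCc5ccccc5)c(OCc5ccccc5)c2)C4)[C@@H](OC(=O)c2cc(OCc5ccccc5)c(OCc5ccccc5)c(OCc5ccccc5)c2)[C@@H](c2ccc(OCc5ccccc5)c(OCc5ccccc5)c2)O3 | intermediate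

12 | 3,4-bis(benzyloxy)benzaldehyde | O=Cc1ccc(OCc2ccccc2)c(OCc2ccccc2)c1 | starting material

13 | 1,2-bis(benzyloxy)-4-ethynylbenzene | C#Cc1ccc(OCc2ccccc2)c(OCc2ccccc2)c1 | intermediate

14 | (Z)-2-[3,4-bis(benzyloxy)phenyl]ethenyl 3,4,5-tris(benzyloxy)benzoate | O=C(O/C=C\c1ccc(OCc2ccccc2)c(OCc2ccccc2)c1)c1cc(OCc2ccccc2)c(OCc2ccccc2)c(OCc2ccccc2)c1 | intermediate

15 | free carbinol, [2-hydroxy-4,6-bis(benzyloxy)phenyl](hydroxy)methyl group at C6 of the upper unit of the dimer (carbinol carbon as both epimers) | OC(c7c(O)cc(OCc5ccccc5)cc7OCc5ccccc5)c1c(OCc5ccccc5)c(Br)c3c(c1OCc5ccccc5)[C@H](c2c(OCc5ccccc5)cc(OCc5ccccc5)c4c2O[C@H](c2ccc(OCc5ccccc5)c(OCc5ccccc5)c2)[C@H](OC(=O)c2cc(OCc5ccccc5)c(OCc5ccccc5)c(OCc5ccccc5)c2)C4)[C@@H](OC(=O)c2cc(OCc5ccccc5)c(OCc5ccccc5)c(OCc5ccccc5)c2)[C@@H](c2ccc(OCc5ccccc5)c(OCc5ccccc5)c2)O3 | intermediate (not isolated)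

16 | ortho-quinone methide, 3,5-bis(benzyloxy)-6-(arylmethylidene)cyclohexa-2,4-dien-1-one with the aryl group being C6 of the upper unit of the dimer (exocyclic geometry labile, not defined) | O=C7C=C(OCc5ccccc5)C=C(OCc5ccccc5)C7=Cc1c(OCc5ccccc5)c(Br)c3c(c1OCc5ccccc5)[C@H](c2c(OCc5ccccc5)cc(OCc5ccccc5)c4c2O[C@H](c2ccc(OCc5ccccc5)c(OCc5ccccc5)c2)[C@H](OC(=O)c2cc(OCc5ccccc5)c(OCc5ccccc5)c(OCc5ccccc5)c2)C4)[C@@H](OC(=O)c2cc(OCc5ccccc5)c(OCc5ccccc5)c(OCc5ccccc5)c2)[C@@H](c2ccc(OCc5ccccc5)c(OCc5ccccc5)c2)O3 | intermediate (not isolated)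

17 | per-O-benzylated 8-bromo trimer, heptabenzyl epicatechin gallate-(4β→6)-8-bromo heptabenzyl epicatechin gallate-(4β→8)-heptabenzyl epicatechin gallate | O=C(O[C@@H]1[C@@H](c2c(OCc5ccccc5)c(Br)c3c(c2OCc5ccccc5)[C@H](c2c(OCc5ccccc5)cc(OCc5ccccc5)c4c2O[C@H](c2ccc(OCc5ccccc5)c(OCc5ccccc5)c2)[C@H](OC(=O)c2cc(OCc5ccccc5)c(OCc5ccccc5)c(OCc5ccccc5)c2)C4)[C@@H](OC(=O)c2cc(OCc5ccccc5)c(OCc5ccccc5)c(OCc5ccccc5)c2)[C@@H](c2ccc(OCc5ccccc5)c(OCc5ccccc5)c2)O3)c2c(OCc5ccccc5)cc(OCc5ccccc5)cc2O[C@@H]1c1ccc(OCc5ccccc5)c(OCc5ccccc5)c1)c1cc(OCc5ccccc5)c(OCc5ccccc5)c(OCc5ccccc5)c1 | intermediate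

18 | epicatechin-3-O-gallate-(4β→6)-epicatechin-3-O-gallate-(4β→8)-epicatechin-3-O-gallate | O=C(O[C@@H]1[C@@H](c2c(O)cc3c(c2O)[C@H](c2c(O)cc(O)c4c2O[C@H](c2ccc(O)c(O)c2)[C@H](OC(=O)c2cc(O)c(O)c(O)c2)C4)[C@@H](OC(=O)c2cc(O)c(O)c(O)c2)[C@@H](c2ccc(O)c(O)c2)O3)c2c(O)cc(O)cc2O[C@@H]1c1ccc(O)c(O)c1)c1cc(O)c(O)c(O)c1 | target

**Step count and risks**

Total step count: 12. Longest linear sequence: 10 steps (steps 1 to 8, 11 and 12, from 1).

Step 11 (most likely to fail). The cycloaddition may show poor control of the attacked face or of the trans disposition at C4, and the quinone methide may be diverted into Friedel–Crafts self-condensation instead of cycloaddition. The fallback uses the established Lewis acid interflavan coupling and sets out from 6 and 4. TMSOTf-promoted coupling of 6 with an excess of 4 at −78 °C should give the 8-bromo dimer F1 with the 4β→8 bond, exactly as in step 6. A second TMSOTf coupling of F1 with 6, now the bromine-capped top electrophile, should form the 4β→6 bond at the free C6 of the middle unit, anti to the gallate, and give the dibromo trimer F2. Attack at C6 of the bottom unit is expected as a competing process, so the regioisomer has to be removed by chromatography. Hydrogenolysis of F2 under the conditions of step 12 removes both bromines and all benzyl groups and comes back to the route at 18.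

Step 7. Hydrodeiodination may outrun CO insertion at the doubly ortho-substituted aryl palladium, or insertion into the C–Br bond may compete. The fallback moves the formylation to the monomer and sets out from 6. Vilsmeier–Haack formylation of 6 (POCl3, DMF, 0 °C to rt, then aqueous sodium acetate) should go to C6, the only free ring A position, and give the 6-formyl-8-bromo electrophile F3. TMSOTf-promoted coupling of F3 with 4 should then give 9 directly, which by-passes 7 and 8 and comes back to the route at 9.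

Step 8. Addition to the hindered, electron-rich aldehyde may be sluggish, or the product may ionise prematurely and be arylated a second time. The fallback replaces the boron template by a magnesium chelate and sets out from 10. EtMgBr in Et2O/toluene should give bromomagnesium 3,5-bis(benzyloxy)phenoxide F4. Addition of 9 in toluene at rt should give, through a six-membered magnesium chelate that directs the ortho carbon onto the aldehyde, the carbinol 15 after work-up with aqueous ammonium chloride. Crude 15 is used at once in step 11 without pinacol, so the fallback comes back to the route at 15.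

Further compounds

F1 | step 11 | 8-bromo dimer, 8-bromo heptabenzyl epicatechin gallate-(4β→8)-heptabenzyl epicatechin gallate | c1c(OCc5ccccc5)c(Br)c3c(c1OCc5ccccc5)[C@H](c2c(OCc5ccccc5)cc(OCc5ccccc5)c4c2O[C@H](c2ccc(OCc5ccccc5)c(OCc5ccccc5)c2)[C@H](OC(=O)c2cc(OCc5ccccc5)c(OCc5ccccc5)c(OCc5ccccc5)c2)C4)[C@@H](OC(=O)c2cc(OCc5ccccc5)c(OCc5ccccc5)c(OCc5ccccc5)c2)[C@@H](c2ccc(OCc5ccccc5)c(OCc5ccccc5)c2)O3

F2 | step 11 | dibromo trimer, 8-bromo heptabenzyl epicatechin gallate-(4β→6)-8-bromo heptabenzyl epicatechin gallate-(4β→8)-heptabenzyl epicatechin gallate | O=C(O[C@@H]1[C@@H](c2c(OCc5ccccc5)c(Br)c3c(c2OCc5ccccc5)[C@H](c2c(OCc5ccccc5)cc(OCc5ccccc5)c4c2O[C@H](c2ccc(OCc5ccccc5)c(OCc5ccccc5)c2)[C@H](OC(=O)c2cc(OCc5ccccc5)c(OCc5ccccc5)c(OCc5ccccc5)c2)C4)[C@@H](OC(=O)c2cc(OCc5ccccc5)c(OCc5ccccc5)c(OCc5ccccc5)c2)[C@@H](c2ccc(OCc5ccccc5)c(OCc5ccccc5)c2)O3)c2c(OCc5ccccc5)cc(OCc5ccccc5)c(Br)c2O[C@@H]1c1ccc(OCc5ccccc5)c(OCc5ccccc5)c1)c1cc(OCc5ccccc5)c(OCc5ccccc5)c(OCc5ccccc5)c1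

F3 | step 7 | 8-bromo-6-formyl-4β-(2-ethoxyethoxy) heptabenzyl epicatechin gallate | CCOCCO[C@@H]1[C@@H](OC(=O)c2cc(OCc5ccccc5)c(OCc5ccccc5)c(OCc5ccccc5)c2)[C@@H](c2ccc(OCc5ccccc5)c(OCc5ccccc5)c2)Oc2c(Br)c(OCc5ccccc5)c(C=O)c(OCc5ccccc5)c12

F4 | step 8 | bromomagnesium 3,5-bis(benzyloxy)phenoxide | Br[Mg]Oc1cc(OCc2ccccc2)cc(OCc2ccccc2)c1
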